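**Conventions and assumptions**

- Labdane locants of the target are used for every intermediate: ring A = C1–C5 and C10, ring B = C5–C10, C17 = methyl on C8, C18 = 4α-methyl, C19 = 4β-CH2O, C20 = 10β-methyl. β is the face of C20, α the face of H-5.
- Assumption: the (R)-configured oxazaborolidinium catalyst of step 5 delivers the enantiomer drawn, by analogy with the formyl C–H···O binding model for enals. If the sense is opposite, the (S)-catalyst, equally available, is used.
- Assumption: potassium [2-(benzyloxy)ethyl]trifluoroborate (16) is purchased.

## Analysis of the target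

Compound 31 is 2α,6α,19-trihydroxylabda-8,13-dien-15,16-olide, (2R,4S,5R,6S,10S) in labdane numbering. It is a trans-fused decalin whose tetrasubstituted C8=C9 alkene carries the C17 methyl and a two-carbon arm (C11–C12) ending in a β-substituted butenolide (C13–C16). The five stereocentres lie on ring A or next to it. C10 (β-methyl) and C4 (β-CH2OH, α-methyl) are quaternary and flank the C5 methine (α-H), and their β substituents are syn-axial. The hydroxyls at C2 and C6 are both α and equatorial: the thermodynamically preferred epimers, but not the ones that hydride attack gives, because C19 and C20 screen the β face of both carbonyls. Sensitive groups are the butenolide (base, nucleophiles, electron-transfer reductants), the 8-ene next to a C6 oxygen function (a 6-ketone can draw the alkene into conjugation) and three free hydroxyls. The hard points are the two 1,3-related quaternary carbons around C5, the two equatorial carbinols, and an alkene whose position must be fixed without leaving a stereocentre at C9. The strategy rests on C7: it sits between the C6 oxygen and C8 of the alkene, so with C6 as the ketone of a β-keto ester a C7 radical can add to C8 of an ethylidene unit on C10, and the alkene is rebuilt as C8=C9 when the C9 radical is oxidised.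

## Retrosynthetic reasoning

**C12–C13.** The butenolide is cut off first, as bromide 28, leaving the decalin as primary iodide 27 (used as zinc reagent 29). The butenolide would not survive the reduction that sets C2 and C6, so it has to arrive after it. The bond chosen joins an unhindered CH2 to an activated alkenyl bromide, and the forward coupling only has to spare silyl ethers, which fall off in the last step (30 to 31).

**C2–H, C6–H and the benzyl ethers.** Iodide 27 comes from tetraol 25 through 26, and 25 from dione 24. Both carbinols are equatorial, so they are set together under thermodynamic control on the rigid decalin, in the operation that also frees O12 and O19. Carrying C2 as a ketone up to this point avoids an early equatorial-selective reduction on a flexible ring, which hydride reagents would not deliver.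

**C7 substituents.** Dione 24 is 22 without the chlorine and the ester at C7 (through 23). Both groups are traceless: the ester makes C7 oxidisable, and the chlorine stops the ring-closure product from being oxidised again and blocks C7 against alkene migration.

**C7–C8 (ring B).** Compound 22 is opened between C7 and C8 to chloro β-keto ester 20. Cutting here, and not at C5–C10 or C9–C10, leaves all three ring A stereocentres in a monocyclic precursor and lets the tetrasubstituted alkene form in the ring closure itself. The forward reaction must add the C7 radical to C8 (6-endo) and regenerate the alkene at C8=C9.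

**C6–C7.** Compound 20 is the chlorination product of β-keto ester 19, which is the one-carbon-plus-ester homologue of aldehyde 18. The aldehyde is the function that controls the regiochemistry of the ring A cycloaddition, so it is reused, not replaced.

**C9–C11 and C8–C9.** The alkenyl unit on C10 of 18 (through 17) is cut at C9–C11 into enol triflate 15 and trifluoroborate 16. Triflate 15 comes from ethyl ketone 13, whose C8–C9 bond is made by adding an ethyl nucleophile to aldehyde 11, itself the reduced form of the C9 ester in 10. The ketone can enolise only towards C8 because C10 is quaternary, so the alkene position is unambiguous. Its geometry is irrelevant, since C9 becomes planar in the key step.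

**C1–C10 and C4–C5 (ring A).** Acetal 10 is the protected form of cycloadduct 9, which is cut into diene 4 and dienophile 8. One [4+2] step sets C4, C5 and C10, and the silyl enol ether it leaves masks the C2 ketone until step 12.

**Fragments.** Diene 4 is the silyl enol ether of enone 3, made from 1 and 2 (C3=C4). Dienophile 8 is the hydrolysed form of 7, made from 5 and 6 (C5=C10).

## Alternatives that were turned down

**Alternative 1:** Ring A is closed last, at C3–C4. A ring B nitrile with a three-carbon tosylate arm on C10, A1, is deprotonated at C4 with KN(SiMe3)2 and the nitrile anion displaces the C3 tosylate to give the trans-decalin with an axial C19 nitrile, A2.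
- For: a 6-exo-tet alkylation of a nitrile anion is dependable, and the small cyano group tends to take the axial position in a chair-like closure, which is the C19 orientation needed. On the C4 stereocentre this route is probably stronger than the chosen one, where C4 depends on the endo rule of a cycloaddition.
- Against: ring B must first be built with C5, C6 and C10 set one by one and with the tetrasubstituted alkene already in place. The hindered axial nitrile needs two reductions to become CH2OH. The 3-furyl group must be oxidised regioselectively to the butenolide beside an alkene that reacts readily with the usual oxidants.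
- Comparison: the chosen route sets the three ring A centres in one step and forms the alkene in the ring closure. That concentrates the risk in fewer operations.

**Alternative 2:** Both rings come from a ten-membered dienedione, A3. Soft enolisation of the C6 ketone (MgBr2·OEt2, i-Pr2NEt) lets C5 add across the ring to C10 of the C2 dienone and gives the trans-fused 8-ene-2,6-dione A4.
- For: on paper this is the shortest ring construction. A4 is the same kind of late dione as 24, so the end game would be shared, and on step economy of the ring-forming event it is stronger.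
- Against: the medium ring with a tetrasubstituted alkene inside a conjugated diene is hard to close. The C6 ketone enolises more readily towards C7 (also allylic) than towards C5. The acceptor carbon C10 is fully substituted and competes with 1,6-addition at C8. The ring fusion depends on a macrocycle conformation that cannot be predicted with confidence from the single C4 stereocentre.
- Comparison: the chosen route reaches 24 by closures whose ring size and regiochemistry are dictated by substitution.

**Alternative 3:** Ring A is closed at C4–C5. Zerovalent palladium (from Pd(OAc)2 and P(t-Bu)3) with NaN(SiMe3)2 couples the C4 nitrile anion of enol triflate A5 with its C5 triflate to give the 5-ene nitrile A6, and hydroboration then adds H to C5 and OH to C6.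
- For: cis addition of the borane from the α face would set 5α-H and 6α-OH together under kinetic control. That is stronger than the late thermodynamic reduction used here.
- Against: the C4 configuration is decided in a reductive elimination that hardly distinguishes methyl from cyano. The alkenylation of a nitrile anion to a quaternary centre is less established than the arylation. A6 still lacks the C8=C9 alkene, C17 and the side chain, all of which would have to be grafted onto an oxygen function at C9 next to the quaternary C10.
- Comparison: the chosen route has ring B complete, with alkene and C17, at the moment it closes, and pays for it with a thermodynamic reduction at C6.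

Key step: step 15

## Route

Step 1
Reactants: 1 1-(benzyloxy)propan-2-one; 2 1-(triphenylphosphoranylidene)propan-2-one
Product: 3 (E)-5-(benzyloxy)-4-methylpent-3-en-2-one
Conditions: PhMe, 110 °C; chromatography
Reagents that add atoms: none
Why: Wittig olefination of an activated α-alkoxy ketone with a stabilised keto ylide; the larger benzyloxymethyl group should end up trans to the acetyl group, and the minor (Z)-isomer is removed by chromatography.

Step 2
Reactants: 3 (E)-5-(benzyloxy)-4-methylpent-3-en-2-one
Product: 4 (E)-{[5-(benzyloxy)-4-methylpenta-1,3-dien-2-yl]oxy}triisopropylsilane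
Conditions: i-Pr3SiOTf, Et3N, CH2Cl2, 0 °C
Reagents that add atoms: triisopropylsilyl trifluoromethanesulfonate, CC(C)[Si](OS(=O)(=O)C(F)(F)F)(C(C)C)C(C)C
Why: Soft enolisation of the methyl ketone gives the cross-conjugated 2-silyloxydiene and leaves the trisubstituted alkene geometry untouched. The bulky silyl group makes the enol ether robust enough to mask the C2 ketone up to step 12.

Step 3
Reactants: 5 2,2-dimethoxyacetaldehyde; 6 methyl 2-(triphenylphosphoranylidene)propanoate
Product: 7 methyl (E)-4,4-dimethoxy-2-methylbut-2-enoate
Conditions: CH2Cl2, 25 °C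
Reagents that add atoms: none
Why: Wittig reaction of a stabilised α-branched ester ylide with an aldehyde, (E)-selective, so the acetal carbon and the ester are trans.

Step 4
Reactants: 7 methyl (E)-4,4-dimethoxy-2-methylbut-2-enoate
Product: 8 methyl (E)-2-methyl-4-oxobut-2-enoate
Conditions: TsOH·H2O (cat.), acetone–H2O, 25 °C
Reagents that add atoms: water, O
Why: Acid hydrolysis of a dimethyl acetal; the conjugated (E)-enal ester is the more stable geometry and should persist.

Step 5
Reactants: 4 (E)-{[5-(benzyloxy)-4-methylpenta-1,3-dien-2-yl]oxy}triisopropylsilane; 8 methyl (E)-2-methyl-4-oxobut-2-enoate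
Product: 9 methyl (1S,5S,6S)-5-[(benzyloxy)methyl]-6-formyl-1,5-dimethyl-3-[(triisopropylsilyl)oxy]cyclohex-3-ene-1-carboxylate (labdane locants: 10β-methyl, 10α-ester, 5β-formyl, 4β-CH2OBn, 4α-methyl, C2 silyl enol ether)
Conditions: (R)-1-(2-methylphenyl)-3,3-diphenyltetrahydro-1H,3H-pyrrolo[1,2-c][1,3,2]oxazaborole (20 mol %), HN(SO2CF3)2 (20 mol %), CH2Cl2, −78 → −40 °C
Reagents that add atoms: none
Why: Catalytic enantioselective Diels–Alder reaction in which the chiral oxazaborolidinium ion binds the formyl group, so the nucleophilic C1 of the 2-silyloxydiene bonds to C10 (β to the aldehyde) and C4 bonds to C5. Suprafacial addition to the (E)-dienophile puts C6 and C9 trans, the formyl-endo transition state with the benzyloxymethyl group in the outside position of the diene puts C19 cis to C6 and C20, and the catalyst shields one face of the dienophile and thereby sets the absolute configuration of C4, C5 and C10.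

Step 6
Reactants: 9 ring A cycloadduct (formyl ester)
Product: 10 methyl (1S,5S,6S)-5-[(benzyloxy)methyl]-6-(dimethoxymethyl)-1,5-dimethyl-3-[(triisopropylsilyl)oxy]cyclohex-3-ene-1-carboxylate (C6 dimethyl acetal of 9)
Conditions: CH(OMe)3, MeOH, PPTS (cat.), 0 → 25 °C
Reagents that add atoms: trimethyl orthoformate, COC(OC)OC
Why: Acetalisation of the aldehyde under buffered acid with orthoformate as water scavenger; the hindered triisopropylsilyl enol ether is expected to outlast the fast aldehyde reaction.

Step 7
Reactants: 10 ring A acetal ester
Product: 11 C9 aldehyde: 5-[(benzyloxy)methyl]-6-(dimethoxymethyl)-1,5-dimethyl-3-[(triisopropylsilyl)oxy]cyclohex-3-ene-1-carbaldehyde, ring stereocentres as in 9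
Conditions: i-Bu2AlH (1.1 equiv), CH2Cl2, −78 °C; aq. KNaC4H4O6
Reagents that add atoms: none
Why: Partial reduction of a methyl ester on a quaternary carbon; the crowded aluminium hemiacetal should persist at −78 °C and release the aldehyde only on work-up.

Step 8
Reactants: 11 C9 aldehyde
Product: 12 C9 carbinol: 1-[ring A of 11]propan-1-ol, both C9 epimers
Conditions: EtMgBr, THF, −78 → 0 °C; aq. NH4Cl
Reagents that add atoms: ethylmagnesium bromide, CC[Mg]Br
Why: Grignard addition to a non-enolisable aldehyde brings in C8 and C17; the carbinol configuration is irrelevant because it is oxidised next.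

Step 9
Reactants: 12 C9 carbinol
Product: 13 C9 ethyl ketone: 1-[ring A of 11]propan-1-one
Conditions: Dess–Martin periodinane, NaHCO3, CH2Cl2, 25 °C
Reagents that add atoms: none
Why: Dess–Martin oxidation of a secondary alcohol, buffered so that the acetal and the silyl enol ether are not exposed to acid.

Step 10
Reactants: 13 C9 ethyl ketone
Product: 15 (Z)-enol triflate of 13 (C9–OTf, C8=C9, C17 cis to the triflate), via potassium enolate 14 (not isolated)
Conditions: KN(SiMe3)2, THF, −78 °C; PhN(SO2CF3)2, −78 → 0 °C
Reagents that add atoms: N-phenylbis(trifluoromethanesulfonimide), O=S(=O)(N(c1ccccc1)S(=O)(=O)C(F)(F)F)C(F)(F)F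
Why: The ketone can enolise only towards C8 because C10 is quaternary; O-sulfonylation of the (Z)-enolate fixes the alkene at C8=C9, and its geometry has no consequence later.

Step 11
Reactants: 15 (Z)-enol triflate; 16 potassium [2-(benzyloxy)ethyl]trifluoroborate
Product: 17 ring A bearing on C10 the (E)-5-(benzyloxy)pent-2-en-3-yl group [C9(=C8H–C17H3)–C11H2–C12H2–OBn, C17 trans to C10], with the C6 dimethyl acetal, C2 silyl enol ether and C19 benzyl ether retained
Conditions: PdCl2(dppf)·CH2Cl2 (10 mol %), Cs2CO3, THF–H2O (10:1), 75 °C
Reagents that add atoms: none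
Why: Suzuki–Miyaura coupling of a primary alkyltrifluoroborate with an alkenyl triflate forms C9–C11 with retention of alkene geometry; the tetracoordinate boron reagent avoids the β-alkoxy elimination of other 2-alkoxyethyl organometallics.

Step 12
Reactants: 17 ring A acetal with complete C9 unit
Product: 18 keto aldehyde: 2-[(benzyloxy)methyl]-6-[(E)-5-(benzyloxy)pent-2-en-3-yl]-2,6-dimethyl-4-oxocyclohexane-1-carbaldehyde, stereocentres (labdane C4, C5, C10) as in 9
Conditions: HCl (2 M aq.), THF, 25 → 40 °C
Reagents that add atoms: water, O
Why: Aqueous acid hydrolyses the dimethyl acetal and the silyl enol ether in one operation, while benzyl ethers and the trisubstituted alkene are stable. C5 lies between two quaternary carbons, so enolisation of the aldehyde should be slow.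

Step 13
Reactants: 18 keto aldehyde
Product: 19 β-keto ester: ethyl 3-oxo-3-[ring A of 18]propanoate (C6 ketone, C7 methylene)
Conditions: N2CHCO2Et, SnCl2 (10 mol %), CH2Cl2, 25 °C
Reagents that add atoms: ethyl diazoacetate, CCOC(=O)C=[N+]=[N-]
Why: Roskamp homologation (addition of the diazo ester to the SnCl2-activated aldehyde, 1,2-hydride shift, loss of N2) forms C6–C7 and is selective for the aldehyde over the C2 ketone.

Step 14
Reactants: 19 β-keto ester
Product: 20 chloro β-keto ester: ethyl 2-chloro-3-oxo-3-[ring A of 18]propanoate, both C7 epimers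
Conditions: NCS (1.05 equiv), Mg(ClO4)2 (30 mol %), MeCN, 0 → 25 °C
Reagents that add atoms: N-chlorosuccinimide, O=C1CCC(=O)N1Cl
Why: Electrophilic chlorination of the magnesium-chelated enol of the β-keto ester; the simple C2 ketone and the alkene are far less reactive, and both C7 epimers give the same radical.

Step 15
Reactants: 20 chloro β-keto ester
Product: 22 ethyl 12,19-bis(benzyloxy)-7-chloro-2,6-dioxo-13,14,15,16-tetranorlabd-8-ene-7-carboxylate (5α-H, 10β-methyl, C7 epimers), via 9(11)-ene isomer 21 (not isolated)
Conditions: Mn(OAc)3·2H2O (2.2 equiv), Cu(OAc)2·H2O (1 equiv), degassed AcOH, 50 °C; then TsOH·H2O (10 mol %), PhMe, 60 °C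
Reagents that add atoms: none
Why: Mn(OAc)3 converts the chloro β-keto ester into its trivalent-manganese enolate, and inner-sphere electron transfer releases the electrophilic C7 radical. The closest known reaction type is the oxidative free-radical cyclisation of unsaturated α-chloro β-keto esters with Mn(OAc)3 and Cu(OAc)2, which gives cyclohexanones. Ring B closes in the 6-endo-trig mode: the radical attacks C8, the less substituted alkene carbon, because C9 is fully substituted and the ketone lies inside the forming ring, both of which disfavour the 5-exo path. The trans ring fusion is inherited from ring A, where the C5 and C10 arms are trans; the C7 centre formed here is removed in steps 16 and 17 and C8 and C9 end as sp2 carbons, so no new stereocenter has to be controlled. Divalent copper oxidises the tertiary C9 radical, and loss of the C8 hydrogen gives 22 while loss of a C11 hydrogen gives 21. The acid stage reprotonates 21 at C11 and funnels the C9 cation to the tetrasubstituted alkene; C7 carries no hydrogen at this point, so the alkene cannot slide into conjugation with the C6 ketone. The chlorine keeps 22 from being enolised and oxidised a second time. The step needs regioselectivity in the addition (secured by the substitution at C9) and in the position of the alkene (secured by the equilibration), and the alkene geometry of 20 is irrelevant because C9 becomes planar.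

Step 16
Reactants: 22 chloro keto ester of ring B
Product: 23 ethyl 12,19-bis(benzyloxy)-2,6-dioxo-13,14,15,16-tetranorlabd-8-ene-7-carboxylate (C7 epimers and enol)
Conditions: Zn dust, AcOH, 25 °C
Reagents that add atoms: none
Why: Reductive dehalogenation of an α-chloro β-dicarbonyl compound through its zinc enolate; ketones, benzyl ethers and the alkene are inert.

Step 17
Reactants: 23 β-keto ester of ring B
Product: 24 12,19-bis(benzyloxy)-13,14,15,16-tetranorlabd-8-ene-2,6-dione
Conditions: LiCl, DMSO, H2O, 140 °C
Reagents that add atoms: none
Why: Krapcho dealkoxycarbonylation: chloride dealkylates the ester, the β-keto carboxylate loses CO2, and the resulting dienolate is protonated at C7, which keeps the 8-ene out of conjugation. Any cis-fused material can equilibrate at C5 to the trans-fused ketone.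

Step 18
Reactants: 24 2,6-dione
Product: 25 13,14,15,16-tetranorlabd-8-ene-2α,6α,12,19-tetraol
Conditions: Li, NH3 (liq.)–THF, EtOH, −78 → −33 °C; then NH4Cl
Reagents that add atoms: none
Why: Dissolving-metal reduction gives the thermodynamically preferred equatorial alcohols at C2 and C6 (the axial epimers would be syn-axial to C19 and C20) and cleaves both benzyl ethers; the isolated tetrasubstituted alkene is not reduced.

Step 19
Reactants: 25 tetraol
Product: 26 12-iodo-13,14,15,16-tetranorlabd-8-ene-2α,6α,19-triol
Conditions: I2 (1.1 equiv), PPh3 (1.1 equiv), imidazole, THF, 0 °C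
Reagents that add atoms: iodine, II
Why: Appel-type iodination; with one equivalent of reagent the unhindered primary C12 hydroxyl should react far faster than the neopentyl C19 hydroxyl and the two secondary ones.

Step 20
Reactants: 26 iodo triol
Product: 27 12-iodo-2α,6α,19-tris(triethylsilyloxy)-13,14,15,16-tetranorlabd-8-ene
Conditions: Et3SiOTf, 2,6-lutidine, CH2Cl2, −78 → 0 °C
Reagents that add atoms: triethylsilyl trifluoromethanesulfonate, CC[Si](CC)(CC)OS(=O)(=O)C(F)(F)F
Why: Silylation with a silyl triflate is strong enough for the hindered 6α-hydroxyl and leaves the primary iodide untouched.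

Step 21
Reactants: 27 tris(triethylsilyl) iodide; 28 4-bromofuran-2(5H)-one
Product: 30 2α,6α,19-tris(triethylsilyloxy)labda-8,13-dien-15,16-olide, via alkylzinc iodide 29 (not isolated)
Conditions: Zn dust, LiCl, THF, 40 °C; then 28, Pd(OAc)2 (3 mol %), SPhos (6 mol %), THF, 25 °C
Reagents that add atoms: none
Why: Zinc insertion into the primary iodide followed by Negishi coupling with the activated alkenyl bromide forms C12–C13; silyl ethers and the lactone tolerate the organozinc reagent.

Step 22
Reactants: 30 tris(triethylsilyl) ether of the target
Product: 31 2α,6α,19-trihydroxylabda-8,13-dien-15,16-olide, (2R,4S,5R,6S,10S)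
Conditions: HF·pyridine, THF, 0 → 25 °C
Reagents that add atoms: none
Why: Fluoride-mediated cleavage of the three triethylsilyl ethers under mildly acidic conditions that the butenolide and the alkene tolerate.

## Compound list

1 | 1-(benzyloxy)propan-2-one | CC(=O)COCc1ccccc1 | starting material
2 | 1-(triphenylphosphoranylidene)propan-2-one | CC(=O)C=P(c1ccccc1)(c1ccccc1)c1ccccc1 | starting material
3 | (E)-5-(benzyloxy)-4-methylpent-3-en-2-one | CC(=O)/C=C(\C)COCc1ccccc1 | intermediate
4 | (E)-{[5-(benzyloxy)-4-methylpenta-1,3-dien-2-yl]oxy}triisopropylsilane | C=C(O[Si](C(C)C)(C(C)C)C(C)C)/C=C(\C)COCc1ccccc1 | intermediate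
5 | 2,2-dimethoxyacetaldehyde | COC(OC)C=O | starting material
6 | methyl 2-(triphenylphosphoranylidene)propanoate | COC(=O)C(C)=P(c1ccccc1)(c1ccccc1)c1ccccc1 | starting material
7 | methyl (E)-4,4-dimethoxy-2-methylbut-2-enoate | COC(OC)/C=C(\C)C(=O)OC | intermediate
8 | methyl (E)-2-methyl-4-oxobut-2-enoate | O=C/C=C(\C)C(=O)OC | intermediate
9 | methyl (1S,5S,6S)-5-[(benzyloxy)methyl]-6-formyl-1,5-dimethyl-3-[(triisopropylsilyl)oxy]cyclohex-3-ene-1-carboxylate | COC(=O)[C@@]1(C)CC(O[Si](C(C)C)(C(C)C)C(C)C)=C[C@](C)(COCc2ccccc2)[C@@H]1C=O | intermediate
10 | C6 dimethyl acetal of 9 | COC(=O)[C@@]1(C)CC(O[Si](C(C)C)(C(C)C)C(C)C)=C[C@](C)(COCc2ccccc2)[C@@H]1C(OC)OC | intermediate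
11 | C9 aldehyde (ester of 10 reduced to formyl) | O=C[C@@]1(C)CC(O[Si](C(C)C)(C(C)C)C(C)C)=C[C@](C)(COCc2ccccc2)[C@@H]1C(OC)OC | intermediate
12 | C9 carbinol, both C9 epimers | CCC(O)[C@@]1(C)CC(O[Si](C(C)C)(C(C)C)C(C)C)=C[C@](C)(COCc2ccccc2)[C@@H]1C(OC)OC | intermediate
13 | C9 ethyl ketone | CCC(=O)[C@@]1(C)CC(O[Si](C(C)C)(C(C)C)C(C)C)=C[C@](C)(COCc2ccccc2)[C@@H]1C(OC)OC | intermediate
14 | potassium (Z)-enolate of 13 | [K+].C/C=C(\[O-])[C@@]1(C)CC(O[Si](C(C)C)(C(C)C)C(C)C)=C[C@](C)(COCc2ccccc2)[C@@H]1C(OC)OC | intermediate
15 | (Z)-enol triflate of 13 | C/C=C(\OS(=O)(=O)C(F)(F)F)[C@@]1(C)CC(O[Si](C(C)C)(C(C)C)C(C)C)=C[C@](C)(COCc2ccccc2)[C@@H]1C(OC)OC | intermediate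
16 | potassium [2-(benzyloxy)ethyl]trifluoroborate | [K+].F[B-](F)(F)CCOCc1ccccc1 | starting material
17 | ring A with (E)-5-(benzyloxy)pent-2-en-3-yl group on C10, C6 dimethyl acetal, C2 silyl enol ether | C/C=C(\CCOCc3ccccc3)[C@@]1(C)CC(O[Si](C(C)C)(C(C)C)C(C)C)=C[C@](C)(COCc2ccccc2)[C@@H]1C(OC)OC | intermediate
18 | keto aldehyde (C2 ketone, C6 formyl) | C/C=C(\CCOCc3ccccc3)[C@@]1(C)CC(=O)C[C@](C)(COCc2ccccc2)[C@@H]1C=O | intermediate
19 | β-keto ester (ethyl ester, C7 methylene) | C/C=C(\CCOCc3ccccc3)[C@@]1(C)CC(=O)C[C@](C)(COCc2ccccc2)[C@@H]1C(=O)CC(=O)OCC | intermediate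
20 | chloro β-keto ester, C7 epimers (key-step precursor) | C/C=C(\CCOCc3ccccc3)[C@@]1(C)CC(=O)C[C@](C)(COCc2ccccc2)[C@@H]1C(=O)C(Cl)C(=O)OCC | intermediate
21 | 9(11)-ene regioisomer of 22 (mixture at C7, C8 and of alkene geometry) | CC1C(=CCOCc3ccccc3)[C@@]2(C)CC(=O)C[C@](C)(COCc4ccccc4)[C@@H]2C(=O)C1(Cl)C(=O)OCC | intermediate
22 | ethyl 12,19-bis(benzyloxy)-7-chloro-2,6-dioxo-13,14,15,16-tetranorlabd-8-ene-7-carboxylate, C7 epimers (key-step product) | CC1=C(CCOCc3ccccc3)[C@@]2(C)CC(=O)C[C@](C)(COCc4ccccc4)[C@@H]2C(=O)C1(Cl)C(=O)OCC | intermediate
23 | ethyl 12,19-bis(benzyloxy)-2,6-dioxo-13,14,15,16-tetranorlabd-8-ene-7-carboxylate | CC1=C(CCOCc3ccccc3)[C@@]2(C)CC(=O)C[C@](C)(COCc4ccccc4)[C@@H]2C(=O)C1C(=O)OCC | intermediate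
24 | 12,19-bis(benzyloxy)-13,14,15,16-tetranorlabd-8-ene-2,6-dione | CC1=C(CCOCc3ccccc3)[C@@]2(C)CC(=O)C[C@](C)(COCc4ccccc4)[C@@H]2C(=O)C1 | intermediate
25 | 13,14,15,16-tetranorlabd-8-ene-2α,6α,12,19-tetraol | CC1=C(CCO)[C@@]2(C)C[C@@H](O)C[C@](C)(CO)[C@@H]2[C@@H](O)C1 | intermediate
26 | 12-iodo-13,14,15,16-tetranorlabd-8-ene-2α,6α,19-triol | CC1=C(CCI)[C@@]2(C)C[C@@H](O)C[C@](C)(CO)[C@@H]2[C@@H](O)C1 | intermediate
27 | 12-iodo-2α,6α,19-tris(triethylsilyloxy)-13,14,15,16-tetranorlabd-8-ene | CC1=C(CCI)[C@@]2(C)C[C@@H](O[Si](CC)(CC)CC)C[C@](C)(CO[Si](CC)(CC)CC)[C@@H]2[C@@H](O[Si](CC)(CC)CC)C1 | intermediate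
28 | 4-bromofuran-2(5H)-one | O=C1OCC(Br)=C1 | starting material
29 | C12 alkylzinc iodide of 27 | CC1=C(CC[Zn]I)[C@@]2(C)C[C@@H](O[Si](CC)(CC)CC)C[C@](C)(CO[Si](CC)(CC)CC)[C@@H]2[C@@H](O[Si](CC)(CC)CC)C1 | intermediate
30 | 2α,6α,19-tris(triethylsilyloxy)labda-8,13-dien-15,16-olide | CC1=C(CCC3=CC(=O)OC3)[C@@]2(C)C[C@@H](O[Si](CC)(CC)CC)C[C@](C)(CO[Si](CC)(CC)CC)[C@@H]2[C@@H](O[Si](CC)(CC)CC)C1 | intermediate
31 | 2α,6α,19-trihydroxylabda-8,13-dien-15,16-olide, (2R,4S,5R,6S,10S) | CC1=C(CCC2=CC(=O)OC2)[C@@]2(C)C[C@@H](O)C[C@](C)(CO)[C@@H]2[C@@H](O)C1 | target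

## Step count and least certain steps

Total: 22 steps. Longest linear sequence: 20 steps (steps 1–2 or 3–4, then 5–22).

**Step 15 (key step).** The termination is the weak point. The C9 radical may lose a C11 hydrogen instead of the C8 hydrogen, or the derived cation may be captured by acetate or by the C7 ester carbonyl (lactonisation). The acid stage meant to repair the alkene position may instead ionise the allylic benzyl ether of 21. A 1,5-hydrogen shift from the C19 methylene to the C7 radical could also compete with cyclisation. The fallback keeps the same C7–C8 bond but caps the cyclised radical with chlorine instead of oxidising it. From 19, NCS (2.2 equiv) with Mg(ClO4)2 gives the α,α-dichloro β-keto ester F1. CuCl with 2,2'-bipyridine (monovalent copper, catalytic) in 1,2-dichloroethane at 80 °C gives the 6-endo atom-transfer product, the 7,9-dichloride F2. Loss of HCl from the tertiary C9 chloride (TsOH·H2O, PhMe, 80 °C) returns the route to 22.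

**Step 5.** Facial and endo selectivity may erode if the hindered partners react stepwise (Mukaiyama–Michael, then ring closure) or if silyl triflimide released from the diene catalyses a background reaction. The (Z)-methyl of the diene also slows the concerted path. The fallback gives up asymmetric catalysis: 4 and 8 are combined with Me2AlCl to give racemic material, that is 9 together with its enantiomer F3, and 9 is obtained by preparative chromatography on a chiral stationary phase. It returns at 9.

**Step 11.** Oxidative addition and transmetalation at the enol triflate next to the quaternary C10 may be slow, which would let triflate hydrolysis and protodeboronation take over. The fallback builds the arm in a higher oxidation state. From 15, Negishi coupling with BrZnCH2CO2t-Bu (Pd2(dba)3, XPhos, THF, 50 °C) gives the tert-butyl ester F4, LiAlH4 reduces it to the homoallylic alcohol F5, and NaH with benzyl bromide returns the route to 17.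

**Step 18.** Base formed during the reduction may move the 8-ene into conjugation with the C6 ketone before electron transfer, leading to over-reduction. Enolisation may also return ketone, and the equatorial selectivity may be incomplete at one centre. The fallback separates the two events and avoids a strongly basic medium. From 24, SmI2 with H2O and Et3N in THF at 0 °C should give the 2α,6α-diol with both benzyl ethers intact, F8, and hydrogenolysis (H2, Pd/C, EtOAc; the tetrasubstituted alkene is inert) returns the route to 25.

**Step 13.** Addition of the diazo ester to an aldehyde flanked by two quaternary carbons may be slow. That leaves time for epimerisation at C5 or for a Lewis-acid-induced closure of the aldehyde onto the C8=C9 alkene. The fallback reaches the β-keto ester by acylation. From 18, NaClO2 with NaH2PO4 and 2-methylbut-2-ene gives the carboxylic acid F6, carbonyldiimidazole gives the acyl imidazole F7, and Mg(O2CCH2CO2Et)2 followed by decarboxylation on work-up returns the route to 19.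

## Further compounds

F1 | step 15 | α,α-dichloro β-keto ester of ring A | C/C=C(\CCOCc3ccccc3)[C@@]1(C)CC(=O)C[C@](C)(COCc2ccccc2)[C@@H]1C(=O)C(Cl)(Cl)C(=O)OCC
F2 | step 15 | ethyl 12,19-bis(benzyloxy)-7,9-dichloro-2,6-dioxo-13,14,15,16-tetranorlabdane-7-carboxylate (mixture at C7, C8, C9) | CC1C(Cl)(CCOCc3ccccc3)[C@@]2(C)CC(=O)C[C@](C)(COCc4ccccc4)[C@@H]2C(=O)C1(Cl)C(=O)OCC
F3 | step 5 | methyl (1R,5R,6R)-5-[(benzyloxy)methyl]-6-formyl-1,5-dimethyl-3-[(triisopropylsilyl)oxy]cyclohex-3-ene-1-carboxylate (enantiomer of 9) | COC(=O)[C@]1(C)CC(O[Si](C(C)C)(C(C)C)C(C)C)=C[C@@](C)(COCc2ccccc2)[C@H]1C=O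
F4 | step 11 | tert-butyl ester with C9(=CHCH3)CH2CO2t-Bu on C10, otherwise as 17 | C/C=C(\CC(=O)OC(C)(C)C)[C@@]1(C)CC(O[Si](C(C)C)(C(C)C)C(C)C)=C[C@](C)(COCc2ccccc2)[C@@H]1C(OC)OC
F5 | step 11 | homoallylic alcohol with C9(=CHCH3)CH2CH2OH on C10, otherwise as 17 | C/C=C(\CCO)[C@@]1(C)CC(O[Si](C(C)C)(C(C)C)C(C)C)=C[C@](C)(COCc2ccccc2)[C@@H]1C(OC)OC
F6 | step 13 | C6 carboxylic acid from 18 | C/C=C(\CCOCc3ccccc3)[C@@]1(C)CC(=O)C[C@](C)(COCc2ccccc2)[C@@H]1C(=O)O
F7 | step 13 | C6 acyl imidazole from F6 | C/C=C(\CCOCc3ccccc3)[C@@]1(C)CC(=O)C[C@](C)(COCc2ccccc2)[C@@H]1C(=O)n1ccnc1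
F8 | step 18 | 12,19-bis(benzyloxy)-13,14,15,16-tetranorlabd-8-ene-2α,6α-diol | CC1=C(CCOCc3ccccc3)[C@@]2(C)C[C@@H](O)C[C@](C)(COCc4ccccc4)[C@@H]2[C@@H](O)C1
A1 | alternative 1 | ring B nitrile with C2 silyloxy C3 tosylate arm on C10 (C4 unassigned) | CC1=C(CCc2ccoc2)[C@@](C)(C[C@@H](O[Si](C)(C)C(C)(C)C)COS(=O)(=O)c2ccc(C)cc2)[C@H](C(C)C#N)[C@@H](O[Si](C)(C)C(C)(C)C)C1
A2 | alternative 1 | trans-decalin with axial C19 nitrile, 2α,6α-bis(silyl ether), 3-furyl side chain | CC1=C(CCc2ccoc2)[C@@]2(C)C[C@@H](O[Si](C)(C)C(C)(C)C)C[C@](C)(C#N)[C@@H]2[C@@H](O[Si](C)(C)C(C)(C)C)C1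
A3 | alternative 2 | ten-membered 1(10),8-diene-2,6-dione with C19 nitrile (ring alkene geometries left open) | CC1=C(CCO[Si](C)(C)C(C)(C)C)C(C)=CC(=O)C[C@](C)(C#N)CC(=O)C1
A4 | alternative 2 | trans-fused 8-ene-2,6-dione with C19 nitrile | CC1=C(CCO[Si](C)(C)C(C)(C)C)[C@@]2(C)CC(=O)C[C@](C)(C#N)[C@@H]2C(=O)C1
A5 | alternative 3 | ring B C5 enol triflate with C2 ketal and C4 nitrile arm on C10 (C4 unassigned) | CC(C#N)CC1(OCCO1)C[C@]1(C)[C@@H](O[Si](C)(C)C(C)(C)C)CCC=C1OS(=O)(=O)C(F)(F)F
A6 | alternative 3 | 5-ene bicyclic nitrile with C2 ketal and C9 silyl ether | C1[C@H](O[Si](C)(C)C(C)(C)C)[C@@]2(C)CC3(OCCO3)C[C@](C)(C#N)C2=CC1
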